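## Retrosynthetic overview

1. Target ⇐ hydrogenation of an 11-membered cyclic (Z)-enamide ⇐ ring closure through the lactam nitrogen: the N–H adds across a terminal alkyne (C–N bond; the large ring is formed last).
2. Alkynyl ketone ⇐ thioester + butynylzinc; thioester ⇐ Evans syn-aldol of an aldehyde ester, whose new hydroxyl closes lactone B (C–O).
3. Aldehyde ester ⇐ hydroxy-lactone ⇐ menthyl acetal lactone; lactone A ⇐ decarboxylative N-acyliminium / vinylogous Mannich reaction with a silyloxyfuran, then hydrogenation.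
4. The acid for that step ⇐ tandem Michael addition / methylation of the Boc-L-pyroglutamic acid dianion on a (5S)-menthyloxybutenolide.
5. Ring order: pyrrolidinone (chiral pool) → lactone B carbons (as acetal lactone) → lactone A → lactone B → 11-membered ring.

Assumption: compounds 1, 3, 5, 7 and 9 are bought; "lactone A" is the methyl lactone on the pyrrolidinone carbon next to N, "lactone B" the one fused to the large ring, "menthyl" is (1S,2R,5S)-2-isopropyl-5-methylcyclohexyl.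

## Route

Step 1
Reactants: 1 furfural
Product: 2 5-hydroxyfuran-2(5H)-one (racemic)
Conditions: O2, rose bengal (cat.), hν, MeOH, 20 °C
Reagents that add atoms: dioxygen (O=O)
Why: Dye-sensitised singlet-oxygen [4+2] cycloaddition to the furan and methanolysis of the endoperoxide expel the formyl carbon and leave the hydroxybutenolide (furan photooxygenation).

Step 2
Reactants: 2 5-hydroxyfuran-2(5H)-one; 3 (+)-menthol
Product: 4 (5S)-5-(menthyloxy)furan-2(5H)-one
Conditions: camphorsulfonic acid (cat.), toluene, reflux (−H2O); crystallisation from hexane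
Reagents that add atoms: none
Why: Acid-catalysed acetalisation of the pseudo-acid; the acetal centre epimerises under the acid and the (5S) diastereomer (mirror image of the known crystalline (−)-menthol compound) is collected by crystallisation-induced diastereomer transformation.

Step 3
Reactants: 5 3-methylfuran-2(5H)-one
Product: 6 3-methyl-2-(triisopropylsilyloxy)furan
Conditions: TIPSOTf, Et3N, CH2Cl2, 0 °C
Reagents that add atoms: triisopropylsilyl trifluoromethanesulfonate (CC(C)[Si](OS(=O)(=O)C(F)(F)F)(C(C)C)C(C)C)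
Why: Soft enolisation and O-silylation of the butenolide give the aromatic silyl dienol ether (silyloxyfuran formation).

Step 4
Reactants: 7 (4S)-4-benzyl-1,3-oxazolidin-2-one
Product: 8 (4S)-4-benzyl-3-butanoyl-1,3-oxazolidin-2-one
Conditions: n-BuLi, THF, −78 °C; then butanoyl chloride, −78 → 0 °C
Reagents that add atoms: butanoyl chloride (CCCC(Cl)=O)
Why: N-acylation of the lithiated oxazolidinone (standard loading of the Evans auxiliary).

Step 5
Reactants: 9 Boc-L-pyroglutamic acid; 4 (5S)-5-(menthyloxy)furan-2(5H)-one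
Product: 11 (2S,4S)-1-Boc-4-[(2S,3S,4S)-2-(menthyloxy)-4-methyl-5-oxotetrahydrofuran-3-yl]-5-oxopyrrolidine-2-carboxylic acid, via Michael-adduct dilithium enolate 10 (not isolated)
Conditions: LiN(SiMe3)2 (2.2 equiv), THF, −78 °C; 4, −78 °C; MeI, DMPU, −78 → −30 °C; cold 0.5 M HCl
Reagents that add atoms: iodomethane (CI)
Why: Tandem Michael addition–enolate alkylation: the carboxylate-protected lithium lactam enolate adds to the butenolide anti to its own C2 carboxylate and anti to the menthyloxy group (sets pyrrolidine C4 and lactone C3), and lactone enolate 10 is methylated anti to the new C3 substituent (sets lactone C4).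

Step 6
Reactants: 11 the acid from step 5; 6 3-methyl-2-(triisopropylsilyloxy)furan
Product: 13 tert-butyl (3S,5S)-3-[(2S,3S,4S)-2-(menthyloxy)-4-methyl-5-oxotetrahydrofuran-3-yl]-5-[(2S)-4-methyl-5-oxo-2,5-dihydrofuran-2-yl]-2-oxopyrrolidine-1-carboxylate, via 5-acetoxy N,O-acetal 12 (not isolated)
Conditions: PhI(OAc)2, I2 (0.5 equiv), CH2Cl2, hν (visible), 20 °C; then 6 (2.5 equiv), TMSOTf (20 mol%), −78 → −40 °C
Reagents that add atoms: none
Why: Radical oxidative decarboxylation (acyl hypoiodite, then oxidation of the α-amido radical) gives N,O-acetal 12, whose N-acyliminium ion undergoes a vinylogous Mannich reaction with 6 anti to the bulky C3 substituent (3,5-trans) and with the usual threo preference of silyloxyfurans, setting pyrrolidinone C5 and butenolide C2.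

Step 7
Reactants: 13 the butenolide from step 6
Product: 14 tert-butyl (3S,5S)-3-[(2S,3S,4S)-2-(menthyloxy)-4-methyl-5-oxotetrahydrofuran-3-yl]-5-[(2S,4S)-4-methyl-5-oxotetrahydrofuran-2-yl]-2-oxopyrrolidine-1-carboxylate
Conditions: H2 (1 atm), Rh on carbon (5 wt%), EtOAc, 20 °C
Reagents that add atoms: none
Why: Heterogeneous hydrogenation of the butenolide from the face opposite the pyrrolidinone substituent gives the 2,4-cis methyl lactone A (sets the α-methyl centre).

Step 8
Reactants: 14 the N-Boc bis-lactone from step 7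
Product: 15 (3S,5S)-3-[(3S,4S)-2-hydroxy-4-methyl-5-oxotetrahydrofuran-3-yl]-5-[(2S,4S)-4-methyl-5-oxotetrahydrofuran-2-yl]pyrrolidin-2-one (lactol epimers)
Conditions: CF3CO2H–H2O (4:1), 20 → 40 °C
Reagents that add atoms: water (O)
Why: Acidolysis removes the Boc group and hydrolyses the acyloxy alkyl acetal to the hydroxy-lactone (pseudo-acid); only the anomeric centre is affected.

Step 9
Reactants: 15 the hydroxy-lactone from step 8
Product: 16 methyl (2S,3S)-2-methyl-3-[(3S,5S)-5-((2S,4S)-4-methyl-5-oxotetrahydrofuran-2-yl)-2-oxopyrrolidin-3-yl]-4-oxobutanoate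
Conditions: MeI, KHCO3, DMF, 0 → 20 °C
Reagents that add atoms: iodomethane (CI)
Why: O-alkylation of the ring-opened carboxylate of the pseudo-acid traps the open form as its methyl ester and frees the aldehyde; the weak base avoids α-epimerisation.

Step 10
Reactants: 16 the aldehyde ester from step 9; 8 (4S)-4-benzyl-3-butanoyl-1,3-oxazolidin-2-one
Product: 18 (4S)-4-benzyl-3-{(2S)-2-[(2R,3S,4S)-4-methyl-3-((3S,5S)-5-((2S,4S)-4-methyl-5-oxotetrahydrofuran-2-yl)-2-oxopyrrolidin-3-yl)-5-oxotetrahydrofuran-2-yl]butanoyl}-1,3-oxazolidin-2-one, via aldol adduct 17 (not isolated)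
Conditions: 8 (1.5 equiv), Bu2BOTf, Et3N, CH2Cl2, 0 °C; 16, −78 → 0 °C; H2O2, MeOH, pH 7 buffer; then pyridinium p-toluenesulfonate (cat.), toluene, 60 °C
Reagents that add atoms: none
Why: Evans syn-aldol through the Z-boron enolate (Zimmerman–Traxler chair, auxiliary control) sets the ethyl-bearing centre S and the carbinol centre R, and acid-catalysed lactonisation of 17 onto the methyl ester closes lactone B through its C–O bond with retention, giving the cis ring-fusion pattern.

Step 11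
Reactants: 18 the imide from step 10
Product: 19 S-ethyl (2S)-2-[(2R,3S,4S)-4-methyl-3-((3S,5S)-5-((2S,4S)-4-methyl-5-oxotetrahydrofuran-2-yl)-2-oxopyrrolidin-3-yl)-5-oxotetrahydrofuran-2-yl]butanethioate
Conditions: EtSH, n-BuLi, THF, 0 °C; then 18, 0 °C; aq. NH4Cl
Reagents that add atoms: lithium ethanethiolate, made in the flask from ethanethiol and n-BuLi ([Li+].[S-]CC)
Why: Transthioesterification: the thiolate attacks the exocyclic imide carbonyl and releases the auxiliary, and is too weakly basic to epimerise the α-centre or eliminate the β-acyloxy group.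

Step 12
Reactants: 19 the thioester from step 11
Product: 20 (3S,5S)-3-{(2R,3S,4S)-4-methyl-5-oxo-2-[(3S)-4-oxooct-7-yn-3-yl]tetrahydrofuran-3-yl}-5-[(2S,4S)-4-methyl-5-oxotetrahydrofuran-2-yl]pyrrolidin-2-one
Conditions: 4-bromobut-1-yne, Zn dust, LiCl, THF, 50 °C; then 19, PdCl2(PPh3)2 (5 mol%), toluene–THF, 20 °C
Reagents that add atoms: but-3-yn-1-ylzinc bromide, made in the flask from 4-bromobut-1-yne and Zn (C#CCC[Zn]Br)
Why: Fukuyama coupling (Pd-catalysed thioester–organozinc acyl substitution) forms the ketone under neutral conditions, leaving the lactones, the N–H lactam and the α-stereocentre untouched.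

Step 13
Reactants: 20 the alkynyl ketone from step 12
Product: 21 11-membered cyclic (Z)-enamide (the target with a cis C=C in the N–CH=CH unit of the four-carbon bridge)
Conditions: Ru(2-methylallyl)2(1,5-cyclooctadiene) (10 mol%), bis(dicyclohexylphosphino)methane (12 mol%), H2O (4 equiv), toluene, 90 °C, 2 mM (syringe-pump addition)
Reagents that add atoms: none
Why: Proposed new method: macrocyclising anti-Markovnikov hydroamidation — the Ru catalyst converts the terminal alkyne into a ruthenium vinylidene whose electrophilic α-carbon is attacked by the ruthenium-bound lactam nitrogen, and protonolysis of the alkenyl–Ru bond (the bulky chelating phosphine favouring the Z-alkenyl) releases the cyclic enamide, ring closure being helped by the cis arrangement of the pyrrolidinone and the keto chain on lactone B; the closest known reaction is the intermolecular Ru-catalysed anti-Markovnikov addition of lactams and imides to terminal alkynes, which has not been used to close a ring; no stereocentre is formed or touched.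

Step 14
Reactants: 21 the cyclic enamide from step 13
Product: 22 target CNP0147860.1
Conditions: H2 (1 atm), Pd on carbon (10 wt%), EtOAc, 20 °C
Reagents that add atoms: none
Why: Heterogeneous hydrogenation saturates only the enamide C=C (ketone and lactones are inert) and creates no stereocentre.

## Compound list

1 | furfural | O=Cc1ccco1 | starting material
2 | 5-hydroxyfuran-2(5H)-one (racemic) | OC1OC(=O)C=C1 | intermediate
3 | (+)-menthol, (1S,2R,5S)-2-isopropyl-5-methylcyclohexan-1-ol | CC(C)[C@H]1CC[C@H](C)C[C@@H]1O | starting material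
4 | (5S)-5-(menthyloxy)furan-2(5H)-one | CC(C)[C@H]1CC[C@H](C)C[C@@H]1O[C@H]1OC(=O)C=C1 | intermediate
5 | 3-methylfuran-2(5H)-one | CC1=CCOC1=O | starting material
6 | 3-methyl-2-(triisopropylsilyloxy)furan | Cc1ccoc1O[Si](C(C)C)(C(C)C)C(C)C | intermediate
7 | (4S)-4-benzyl-1,3-oxazolidin-2-one | O=C1N[C@@H](Cc2ccccc2)CO1 | starting material
8 | (4S)-4-benzyl-3-butanoyl-1,3-oxazolidin-2-one | CCCC(=O)N1[C@@H](Cc2ccccc2)COC1=O | intermediate
9 | Boc-L-pyroglutamic acid, (2S)-1-(tert-butoxycarbonyl)-5-oxopyrrolidine-2-carboxylic acid | CC(C)(C)OC(=O)N1[C@@H](CCC1=O)C(=O)O | starting material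
10 | dilithium salt (carboxylate and lactone enolate) of the Michael adduct of 9 and 4, not isolated | CC(C)[C@H]1CC[C@H](C)C[C@@H]1O[C@H]1OC(O[Li])=C[C@@H]1[C@@H]1C[C@H](N(C(=O)OC(C)(C)C)C1=O)C(=O)O[Li] | intermediate
11 | (2S,4S)-1-Boc-4-[(2S,3S,4S)-2-(menthyloxy)-4-methyl-5-oxotetrahydrofuran-3-yl]-5-oxopyrrolidine-2-carboxylic acid | CC(C)[C@H]1CC[C@H](C)C[C@@H]1O[C@H]1OC(=O)[C@@H](C)[C@@H]1[C@@H]1C[C@H](N(C(=O)OC(C)(C)C)C1=O)C(=O)O | intermediate
12 | tert-butyl (3S)-5-acetoxy-3-[(2S,3S,4S)-2-(menthyloxy)-4-methyl-5-oxotetrahydrofuran-3-yl]-2-oxopyrrolidine-1-carboxylate (C5 epimers), not isolated | CC(C)[C@H]1CC[C@H](C)C[C@@H]1O[C@H]1OC(=O)[C@@H](C)[C@@H]1[C@@H]1CC(OC(C)=O)N(C(=O)OC(C)(C)C)C1=O | intermediate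
13 | tert-butyl (3S,5S)-3-[(2S,3S,4S)-2-(menthyloxy)-4-methyl-5-oxotetrahydrofuran-3-yl]-5-[(2S)-4-methyl-5-oxo-2,5-dihydrofuran-2-yl]-2-oxopyrrolidine-1-carboxylate | CC(C)[C@H]1CC[C@H](C)C[C@@H]1O[C@H]1OC(=O)[C@@H](C)[C@@H]1[C@@H]1C[C@H](N(C(=O)OC(C)(C)C)C1=O)[C@@H]1C=C(C)C(=O)O1 | intermediate
14 | tert-butyl (3S,5S)-3-[(2S,3S,4S)-2-(menthyloxy)-4-methyl-5-oxotetrahydrofuran-3-yl]-5-[(2S,4S)-4-methyl-5-oxotetrahydrofuran-2-yl]-2-oxopyrrolidine-1-carboxylate | CC(C)[C@H]1CC[C@H](C)C[C@@H]1O[C@H]1OC(=O)[C@@H](C)[C@@H]1[C@@H]1C[C@H](N(C(=O)OC(C)(C)C)C1=O)[C@@H]1C[C@H](C)C(=O)O1 | intermediate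
15 | (3S,5S)-3-[(3S,4S)-2-hydroxy-4-methyl-5-oxotetrahydrofuran-3-yl]-5-[(2S,4S)-4-methyl-5-oxotetrahydrofuran-2-yl]pyrrolidin-2-one (lactol epimers) | OC1OC(=O)[C@@H](C)[C@@H]1[C@@H]1C[C@H](NC1=O)[C@@H]1C[C@H](C)C(=O)O1 | intermediate
16 | methyl (2S,3S)-2-methyl-3-[(3S,5S)-5-((2S,4S)-4-methyl-5-oxotetrahydrofuran-2-yl)-2-oxopyrrolidin-3-yl]-4-oxobutanoate | O=C[C@H]([C@H](C)C(=O)OC)[C@@H]1C[C@H](NC1=O)[C@@H]1C[C@H](C)C(=O)O1 | intermediate
17 | methyl (2S,3S,4R,5S)-5-{[(4S)-4-benzyl-2-oxo-1,3-oxazolidin-3-yl]carbonyl}-4-hydroxy-2-methyl-3-[(3S,5S)-5-((2S,4S)-4-methyl-5-oxotetrahydrofuran-2-yl)-2-oxopyrrolidin-3-yl]heptanoate, not isolated | O=C1OC[C@H](Cc2ccccc2)N1C(=O)[C@@H](CC)[C@H](O)[C@H]([C@H](C)C(=O)OC)[C@@H]1C[C@H](NC1=O)[C@@H]1C[C@H](C)C(=O)O1 | intermediate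
18 | (4S)-4-benzyl-3-{(2S)-2-[(2R,3S,4S)-4-methyl-3-((3S,5S)-5-((2S,4S)-4-methyl-5-oxotetrahydrofuran-2-yl)-2-oxopyrrolidin-3-yl)-5-oxotetrahydrofuran-2-yl]butanoyl}-1,3-oxazolidin-2-one | O=C1OC[C@H](Cc2ccccc2)N1C(=O)[C@@H](CC)[C@@H]1OC(=O)[C@@H](C)[C@@H]1[C@@H]1C[C@H](NC1=O)[C@@H]1C[C@H](C)C(=O)O1 | intermediate
19 | S-ethyl (2S)-2-[(2R,3S,4S)-4-methyl-3-((3S,5S)-5-((2S,4S)-4-methyl-5-oxotetrahydrofuran-2-yl)-2-oxopyrrolidin-3-yl)-5-oxotetrahydrofuran-2-yl]butanethioate | CCSC(=O)[C@@H](CC)[C@@H]1OC(=O)[C@@H](C)[C@@H]1[C@@H]1C[C@H](NC1=O)[C@@H]1C[C@H](C)C(=O)O1 | intermediate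
20 | (3S,5S)-3-{(2R,3S,4S)-4-methyl-5-oxo-2-[(3S)-4-oxooct-7-yn-3-yl]tetrahydrofuran-3-yl}-5-[(2S,4S)-4-methyl-5-oxotetrahydrofuran-2-yl]pyrrolidin-2-one | C#CCCC(=O)[C@@H](CC)[C@@H]1OC(=O)[C@@H](C)[C@@H]1[C@@H]1C[C@H](NC1=O)[C@@H]1C[C@H](C)C(=O)O1 | intermediate
21 | 11-membered cyclic (Z)-enamide, the target with a cis N–CH=CH double bond in the four-carbon bridge | CC[C@@H]1C(=O)CC/C=C\N2C(=O)[C@@H](C[C@H]2[C@@H]2C[C@H](C)C(=O)O2)[C@@H]2[C@H]1OC(=O)[C@H]2C | intermediate
22 | CNP0147860.1 (tuberostemonone skeleton; all stereocentres S except the lactone B carbinol carbon, R) | CC[C@@H]1C(=O)CCCCN2C(=O)[C@@H](C[C@H]2[C@@H]2C[C@H](C)C(=O)O2)[C@@H]2[C@H]1OC(=O)[C@H]2C | target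

## Step count and risks

Total: 14 steps. Longest linear sequence: 12 steps (1, 2, 5–14, from furfural); 10 steps from Boc-L-pyroglutamic acid.

Most likely to fail:

Step 13 (the new ring closure). Risks are oligomerisation, Markovnikov addition, alkyne hydration and condensation of the N–H with the ketone. The fallback uses known chemistry and sets out from 20. NIS with AgNO3 (cat.) in acetone gives the 1-iodoalkyne F6. Diimide reduction (2-nitrobenzenesulfonohydrazide, Et3N) gives the (Z)-vinyl iodide F7. Copper-catalysed intramolecular amidation of the vinyl iodide (CuI, N,N'-dimethylethylenediamine, Cs2CO3, THF, 60 °C, high dilution), a known way to close macrocyclic enamides, returns to 21.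

Step 6 (configuration at pyrrolidinone C5 is set only by 1,3-induction on a monocyclic N-acyliminium ion; threo/erythro ratio; iodination of the furan). The fallback keeps the chiral-pool centre instead and sets out from 11. EtSH, EDC and DMAP give the S-ethyl thioester F3. Fukuyama coupling with [(2R)-3-methoxy-2-methyl-3-oxopropyl]zinc bromide (from methyl (R)-3-bromo-2-methylpropanoate and Zn; PdCl2(PPh3)2) gives the γ-keto ester F4. Felkin–Anh reduction with Li(s-Bu)3BH at −78 °C (hydride anti to the nitrogen substituent) gives the (S)-hydroxy ester F5. Acid-catalysed lactonisation returns to 14, skipping 12 and 13.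

Step 5 (a dianion must be formed and react twice in one pot; Boc migration or poor solubility could intervene). The fallback uses the documented mono-enolate of a pyroglutamate ester and sets out from 9. Benzyl bromide and KHCO3 give the benzyl ester F1. LiN(SiMe3)2 (1.05 equiv), then 4, then MeI give the methylated benzyl ester adduct F2. Hydrogenolysis (H2, Pd on carbon) returns to 11.

## Further compounds

F1 | step 5 | benzyl (2S)-1-(tert-butoxycarbonyl)-5-oxopyrrolidine-2-carboxylate | CC(C)(C)OC(=O)N1[C@@H](CCC1=O)C(=O)OCc1ccccc1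
F2 | step 5 | benzyl (2S,4S)-1-Boc-4-[(2S,3S,4S)-2-(menthyloxy)-4-methyl-5-oxotetrahydrofuran-3-yl]-5-oxopyrrolidine-2-carboxylate | CC(C)[C@H]1CC[C@H](C)C[C@@H]1O[C@H]1OC(=O)[C@@H](C)[C@@H]1[C@@H]1C[C@H](N(C(=O)OC(C)(C)C)C1=O)C(=O)OCc1ccccc1
F3 | step 6 | S-ethyl thioester of 11 | CC(C)[C@H]1CC[C@H](C)C[C@@H]1O[C@H]1OC(=O)[C@@H](C)[C@@H]1[C@@H]1C[C@H](N(C(=O)OC(C)(C)C)C1=O)C(=O)SCC
F4 | step 6 | methyl (2S)-4-[(2S,4S)-1-Boc-4-((2S,3S,4S)-2-(menthyloxy)-4-methyl-5-oxotetrahydrofuran-3-yl)-5-oxopyrrolidin-2-yl]-2-methyl-4-oxobutanoate | CC(C)[C@H]1CC[C@H](C)C[C@@H]1O[C@H]1OC(=O)[C@@H](C)[C@@H]1[C@@H]1C[C@H](N(C(=O)OC(C)(C)C)C1=O)C(=O)C[C@H](C)C(=O)OC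
F5 | step 6 | methyl (2S,4S)-4-[(2S,4S)-1-Boc-4-((2S,3S,4S)-2-(menthyloxy)-4-methyl-5-oxotetrahydrofuran-3-yl)-5-oxopyrrolidin-2-yl]-4-hydroxy-2-methylbutanoate | CC(C)[C@H]1CC[C@H](C)C[C@@H]1O[C@H]1OC(=O)[C@@H](C)[C@@H]1[C@@H]1C[C@H](N(C(=O)OC(C)(C)C)C1=O)[C@@H](O)C[C@H](C)C(=O)OC
F6 | step 13 | 1-iodoalkyne of 20 (8-iodo-4-oxooct-7-yn-3-yl side chain) | IC#CCCC(=O)[C@@H](CC)[C@@H]1OC(=O)[C@@H](C)[C@@H]1[C@@H]1C[C@H](NC1=O)[C@@H]1C[C@H](C)C(=O)O1
F7 | step 13 | (Z)-vinyl iodide of 20 ((Z)-8-iodo-4-oxooct-7-en-3-yl side chain) | I/C=C\CCC(=O)[C@@H](CC)[C@@H]1OC(=O)[C@@H](C)[C@@H]1[C@@H]1C[C@H](NC1=O)[C@@H]1C[C@H](C)C(=O)O1
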